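**Plan**
- Cuts: first the 7-O-MOM group. Then, in quinone ring B (C1=O, C2-OMe, C3-OMe, C4=O, C5-chromanyl, C6-H), the bonds C4–C5 and C6–C1 are cut together. This gives dimethyl squarate, used as its cobalt metallacycle, and (S)-3-ethynylchroman.
- Enabling feature: the run C1(=O)–C2(OMe)=C3(OMe)–C4(=O) of ring B is a ring-opened squarate with two equivalent acyl ends. C5=C6H has the oxidation level of a terminal alkyne, so one alkyne insertion into a temporary five-membered maleoylcobalt ring builds all of ring B with no regiochemical question.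
- Further cuts: C≡C back to CHO (Corey–Fuchs). Then C3–H/C4–H (hydrogenation), and O1–C2 plus C3=C4 of pyran ring C (salicylaldehyde + acrolein). Last, the aryl–CHO and aryl–O bonds on 2,6-dimethoxyphenol.
- Forward order: ring A (bought arene, oxygenated and formylated), then ring C, the C3 stereocentre, the alkyne, ring B, and finally the free 7-OH.
- Stereochemistry: the single stereocentre C3 comes from carboxylate-directed asymmetric hydrogenation of the 2H-chromene-3-carboxylic acid with Ru(OAc)2[(S)-H8-BINAP]. It is carried on under base-free conditions.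

Key step: step 12

Assumption: the facial sense of the hydrogenation is assigned by analogy with (E)-2-alkylcinnamic acids. For these the (S)-ligand delivers hydrogen to the face that corresponds here to the (3R)-acid; the antipodal ligand serves if the sense proves opposite.

Step 1
Reactants: 1 2,6-dimethoxyphenol
Product: 2 1,3-dimethoxy-2-(methoxymethoxy)benzene
Conditions: MOMCl, i-Pr2NEt, CH2Cl2, 0 °C → rt
Reagents that add atoms: chloromethyl methyl ether (MOMCl), COCCl
Why: Williamson-type O-alkylation of the phenol with an α-chloro ether gives an acetal that is stable to base and organolithium reagents, masks the future 7-OH and can be removed with mild acid at the end.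

Step 2
Reactants: 2 1,3-dimethoxy-2-(methoxymethoxy)benzene
Product: 5 2,4-dimethoxy-3-(methoxymethoxy)phenol, via aryllithium 3 (not isolated), via lithium aryltrimethoxyborate 4 (not isolated)
Conditions: n-BuLi, TMEDA, THF, 0 °C; B(OMe)3, −78 °C → rt; 30% aq H2O2, 0 °C → rt
Reagents that add atoms: hydrogen peroxide, OO; n-butyllithium, [Li]CCCC (lithium of 3 and 4 only); trimethyl borate, COB(OC)OC (boron and methoxy groups of 4 only)
Why: Directed ortho-metalation next to a methoxy group (both positions ortho to the MOM ether are blocked and the two open sites are equivalent by symmetry), followed by borylation and oxidative aryl migration from boron to oxygen, installs the fourth ring oxygen as known for 1,2,3-trialkoxybenzenes.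

Step 3
Reactants: 5 2,4-dimethoxy-3-(methoxymethoxy)phenol
Product: 6 2-hydroxy-3,5-dimethoxy-4-(methoxymethoxy)benzaldehyde
Conditions: MgCl2, Et3N, (CH2O)n, MeCN, reflux
Reagents that add atoms: paraformaldehyde (as formaldehyde), C=O
Why: The magnesium-templated Casnati–Skattebøl formylation is specific for the position ortho to the free phenol, and only one such position is open.

Step 4
Reactants: 6 2-hydroxy-3,5-dimethoxy-4-(methoxymethoxy)benzaldehyde; 7 acrolein
Product: 8 6,8-dimethoxy-7-(methoxymethoxy)-2H-chromene-3-carbaldehyde
Conditions: K2CO3, 1,4-dioxane, reflux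
Reagents that add atoms: none
Why: The base-mediated domino oxa-Michael addition/intramolecular aldol condensation of a salicylaldehyde with acrolein is the standard entry to 2H-chromene-3-carbaldehydes and closes ring C at O1–C2 and C3=C4.

Step 5
Reactants: 8 6,8-dimethoxy-7-(methoxymethoxy)-2H-chromene-3-carbaldehyde
Product: 9 6,8-dimethoxy-7-(methoxymethoxy)-2H-chromene-3-carboxylic acid
Conditions: NaClO2, NaH2PO4, 2-methyl-2-butene, t-BuOH/H2O, rt
Reagents that add atoms: sodium chlorite, [Na+].[O-]Cl=O
Why: The Pinnick oxidation converts an enal into the acid without touching the alkene or the acetal, and the chlorine scavenger protects the electron-rich arene.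

Step 6
Reactants: 9 6,8-dimethoxy-7-(methoxymethoxy)-2H-chromene-3-carboxylic acid
Product: 10 (3R)-6,8-dimethoxy-7-(methoxymethoxy)chroman-3-carboxylic acid
Conditions: Ru(OAc)2[(S)-H8-BINAP] (1 mol %), H2 (5 bar), MeOH, 25 °C
Reagents that add atoms: none
Why: In this Noyori-type asymmetric hydrogenation of a trisubstituted acrylic acid (a reaction type shown for (E)-2-alkylcinnamic and 2H-chromene-3-carboxylic acids) the substrate binds to divalent ruthenium as its carboxylate, and the C2-symmetric diphosphine opens only one alkene face to hydride delivery, which sets C3 as R.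

Step 7
Reactants: 10 (3R)-6,8-dimethoxy-7-(methoxymethoxy)chroman-3-carboxylic acid
Product: 11 [(3S)-6,8-dimethoxy-7-(methoxymethoxy)chroman-3-yl]methanol
Conditions: BH3·THF, THF, 0 °C → rt; aq work-up
Reagents that add atoms: none
Why: Borane reduction of the free acid through its acyloxyborane is chemoselective and non-basic, so C3 is untouched and its descriptor changes to S only through the CIP ranking.

Step 8
Reactants: 11 [(3S)-6,8-dimethoxy-7-(methoxymethoxy)chroman-3-yl]methanol
Product: 12 (3R)-6,8-dimethoxy-7-(methoxymethoxy)chroman-3-carbaldehyde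
Conditions: Dess–Martin periodinane, CH2Cl2, 0 °C → rt
Reagents that add atoms: none
Why: The Dess–Martin oxidation runs near neutrality at or below room temperature, which avoids enolisation and β-elimination of aryloxide in this α-chiral aldehyde, and 12 is used at once.

Step 9
Reactants: 12 (3R)-6,8-dimethoxy-7-(methoxymethoxy)chroman-3-carbaldehyde
Product: 13 (3S)-3-(2,2-dibromoethenyl)-6,8-dimethoxy-7-(methoxymethoxy)chroman
Conditions: CBr4, PPh3, CH2Cl2, 0 °C (ylide pre-formed)
Reagents that add atoms: carbon tetrabromide, BrC(Br)(Br)Br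
Why: The first stage of the Corey–Fuchs homologation is a Wittig-type dibromo-olefination that needs no added base, so the α-stereocentre is retained.

Step 10
Reactants: 13 (3S)-3-(2,2-dibromoethenyl)-6,8-dimethoxy-7-(methoxymethoxy)chroman
Product: 15 (3S)-3-ethynyl-6,8-dimethoxy-7-(methoxymethoxy)chroman, via lithium acetylide 14 (not isolated)
Conditions: n-BuLi (2.1 equiv), THF, −78 °C; then H2O
Reagents that add atoms: n-butyllithium, [Li]CCCC (lithium of 14 only)
Why: In the second stage of the Corey–Fuchs homologation, bromine–lithium exchange, α-elimination with 1,2-hydrogen shift (Fritsch–Buttenberg–Wiechell) and deprotonation give the acetylide that is protonated on quench, while low temperature and exact stoichiometry avoid propargylic deprotonation at C3.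

Step 11
Reactants: 16 dimethyl squarate
Product: 18 chloro(dimethylglyoxime)(pyridine)(2,3-dimethoxymaleoyl)cobalt, CoCl(dmgH2)(py)[C(O)C(OMe)=C(OMe)C(O)], via phosphine complex CoCl(PPh3)2(C6H6O4) 17 (not isolated)
Conditions: ClCo(PPh3)3, degassed PhCl, rt → 50 °C; then dimethylglyoxime, pyridine, rt
Reagents that add atoms: chlorotris(triphenylphosphine)cobalt, ClCo(PPh3)3, Cl[Co-3]([P+](c1ccccc1)(c1ccccc1)c1ccccc1)([P+](c1ccccc1)(c1ccccc1)c1ccccc1)[P+](c1ccccc1)(c1ccccc1)c1ccccc1; dimethylglyoxime, C/C(=N\O)/C(=N/O)/C; pyridine, c1ccncc1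
Why: Oxidative addition of monovalent cobalt into the strained acyl–acyl bond of a cyclobutenedione gives the five-membered maleoyl metallacycle of trivalent cobalt, as known for alkyl- and alkoxycyclobutenediones, and exchange of the phosphines for dimethylglyoxime and pyridine gives an air-stable complex that is more reactive toward alkynes.

Step 12
Reactants: 15 (3S)-3-ethynyl-6,8-dimethoxy-7-(methoxymethoxy)chroman; 18 CoCl(dmgH2)(py)[C(O)C(OMe)=C(OMe)C(O)]
Product: 20 2,3-dimethoxy-5-[(3S)-6,8-dimethoxy-7-(methoxymethoxy)chroman-3-yl]cyclohexa-2,5-diene-1,4-dione, via seven-membered cobaltacycle 19 (not isolated)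
Conditions: CoCl2·6H2O, ClCH2CH2Cl, 80 °C, N2
Reagents that add atoms: none
Why: CoCl2·6H2O takes pyridine from the 18-electron trivalent cobalt complex 18, the terminal alkyne of 15 binds at the vacant site and inserts into one Co–acyl bond (first C–C bond) to give cobaltacycle 19, and reductive elimination then joins the vinyl carbon to the second acyl carbon (second C–C bond) and releases the quinone from monovalent cobalt. The closest known reaction type is the maleoylcobalt/alkyne benzoquinone synthesis, shown for complexes from alkyl- and alkoxycyclobutenediones with terminal and internal alkynes. The one ring closed is six-membered ring B, made as a formal [4+2] annulation in which the four-carbon C(=O)–C(OMe)=C(OMe)–C(=O) unit is joined at both ends to the two alkyne carbons, the closing event being a vinyl–acyl reductive elimination from the seven-membered metallacycle. No stereocentre is made: C3 is a spectator propargylic carbon, and the binding of pyridine by CoCl2 keeps the medium free of the base that could epimerise the product through quinone/quinone-methide tautomerism. The only selectivity question, the orientation of the unsymmetrical alkyne, is void because the dimethoxymaleoyl ligand has two equivalent acyl termini, so both insertion modes lead to 20. Chemoselectivity rests on the alkyne being the only π-ligand of 15 that can reach cobalt, while the aryl ethers and the MOM acetal should be inert to the mild hydrated Lewis acid.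

Step 13
Reactants: 20 2,3-dimethoxy-5-[(3S)-6,8-dimethoxy-7-(methoxymethoxy)chroman-3-yl]cyclohexa-2,5-diene-1,4-dione
Product: 21 2,3-dimethoxy-5-[(3S)-7-hydroxy-6,8-dimethoxychroman-3-yl]cyclohexa-2,5-diene-1,4-dione (target)
Conditions: p-TsOH·H2O (cat.), MeOH, 40 °C
Reagents that add atoms: none
Why: Acid-catalysed transacetalisation of the aryl MOM ether to methanol frees the phenol, the solvent traps the methoxymethyl cation and makes any exchange at the vinylogous-ester methoxy groups degenerate, and the base-free medium preserves C3.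

**Compound list** (in 17–19 dative bonds are written as charge-separated single bonds)
1 | 2,6-dimethoxyphenol | COc1cccc(OC)c1O | starting material
2 | 1,3-dimethoxy-2-(methoxymethoxy)benzene | COCOc1c(OC)cccc1OC | intermediate
3 | [2,4-dimethoxy-3-(methoxymethoxy)phenyl]lithium | [Li]c1ccc(OC)c(OCOC)c1OC | intermediate
4 | lithium trimethoxy[2,4-dimethoxy-3-(methoxymethoxy)phenyl]borate | [Li+].CO[B-](OC)(OC)c1ccc(OC)c(OCOC)c1OC | intermediate
5 | 2,4-dimethoxy-3-(methoxymethoxy)phenol | Oc1ccc(OC)c(OCOC)c1OC | intermediate
6 | 2-hydroxy-3,5-dimethoxy-4-(methoxymethoxy)benzaldehyde | O=Cc1cc(OC)c(OCOC)c(OC)c1O | intermediate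
7 | acrolein | C=CC=O | starting material
8 | 6,8-dimethoxy-7-(methoxymethoxy)-2H-chromene-3-carbaldehyde | O=CC1=Cc2cc(OC)c(OCOC)c(OC)c2OC1 | intermediate
9 | 6,8-dimethoxy-7-(methoxymethoxy)-2H-chromene-3-carboxylic acid | OC(=O)C1=Cc2cc(OC)c(OCOC)c(OC)c2OC1 | intermediate
10 | (3R)-6,8-dimethoxy-7-(methoxymethoxy)chroman-3-carboxylic acid | OC(=O)[C@H]1COc2c(cc(OC)c(OCOC)c2OC)C1 | intermediate
11 | [(3S)-6,8-dimethoxy-7-(methoxymethoxy)chroman-3-yl]methanol | OC[C@H]1COc2c(cc(OC)c(OCOC)c2OC)C1 | intermediate
12 | (3R)-6,8-dimethoxy-7-(methoxymethoxy)chroman-3-carbaldehyde | O=C[C@H]1COc2c(cc(OC)c(OCOC)c2OC)C1 | intermediate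
13 | (3S)-3-(2,2-dibromoethenyl)-6,8-dimethoxy-7-(methoxymethoxy)chroman | BrC(Br)=C[C@H]1COc2c(cc(OC)c(OCOC)c2OC)C1 | intermediate
14 | lithium acetylide of 15 | [Li]C#C[C@H]1COc2c(cc(OC)c(OCOC)c2OC)C1 | intermediate
15 | (3S)-3-ethynyl-6,8-dimethoxy-7-(methoxymethoxy)chroman | C#C[C@H]1COc2c(cc(OC)c(OCOC)c2OC)C1 | intermediate
16 | dimethyl squarate (3,4-dimethoxycyclobut-3-ene-1,2-dione) | COC1=C(OC)C(=O)C1=O | starting material
17 | chlorobis(triphenylphosphine)(2,3-dimethoxymaleoyl)cobalt, CoCl(PPh3)2[C(O)C(OMe)=C(OMe)C(O)] | COC1=C(OC)C(=O)[Co-2](Cl)([P+](c2ccccc2)(c2ccccc2)c2ccccc2)([P+](c2ccccc2)(c2ccccc2)c2ccccc2)C1=O | intermediate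
18 | chloro(dimethylglyoxime)(pyridine)(2,3-dimethoxymaleoyl)cobalt, CoCl(dmgH2)(py)[C(O)C(OMe)=C(OMe)C(O)] | COC1=C(OC)C(=O)[Co-3]2(Cl)([n+]3ccccc3)([N+](O)=C(C)C(C)=[N+]2O)C1=O | intermediate
19 | seven-membered cobaltacycle CoCl(dmgH2)[C(R)=CH–C(O)C(OMe)=C(OMe)C(O)], R = (3R)-chroman-3-yl unit from 15, drawn with the migrated acyl group on the unsubstituted alkyne carbon | COC1=C(OC)C(=O)[Co-2]2(Cl)([N+](O)=C(C)C(C)=[N+]2O)C([C@H]3COc4c(cc(OC)c(OCOC)c4OC)C3)=CC1=O | intermediate
20 | 2,3-dimethoxy-5-[(3S)-6,8-dimethoxy-7-(methoxymethoxy)chroman-3-yl]cyclohexa-2,5-diene-1,4-dione | COC1=C(OC)C(=O)C([C@H]2COc3c(cc(OC)c(OCOC)c3OC)C2)=CC1=O | intermediate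
21 | 2,3-dimethoxy-5-[(3S)-7-hydroxy-6,8-dimethoxychroman-3-yl]cyclohexa-2,5-diene-1,4-dione | COC1=C(OC)C(=O)C([C@H]2COc3c(cc(OC)c(O)c3OC)C2)=CC1=O | target

**Step count:** 13 steps in total. The longest linear sequence is 12 steps (steps 1–10, 12 and 13, from 2,6-dimethoxyphenol). Step 11 is the convergent branch.

**Steps most likely to fail**

1. Step 12.
   - What may go wrong: alkyne uptake may be slow on a metallacycle deactivated by two donor methoxy groups. Thermal decarbonylation of the maleoyl ligand or alkyne oligomerisation at the released monovalent cobalt may compete. Configuration at C3 may erode by base-mediated tautomerisation of the product.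
   - Fallback: it sets out from 15 and 16 and returns at 20, and it also makes step 11 unnecessary. Compound 15 is deprotonated again (n-BuLi, THF, −78 °C) to 14. This adds 1,2 to one carbonyl group of 16 and, after aqueous quench, should give the 4-alkynyl-4-hydroxy-2,3-dimethoxycyclobutenone F1 as a mixture of carbinol epimers, which is of no consequence.
   - Heating in p-xylene at 138 °C (Moore rearrangement: 4π electrocyclic opening, six-membered closure onto the alkyne, hydrogen transfer from the hydroxyl group) should give 20. An alkyl-substituted alkyne is the substituent class that favours the quinone over the five-membered product.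

2. Step 6.
   - What may go wrong: facial selectivity may be poor, because the allylic ring oxygen may compete as a ligand. Turnover with the crowded, electron-rich substrate may be sluggish.
   - Fallback: it sets out from 9 and returns at 11, which also removes step 7. Hydrogenation of 9 over Pd/C (H2, EtOAc) would give the racemic chroman acid F2. Its mixed pivalic anhydride F3 (PivCl, Et3N, THF) would acylate lithiated (S)-4-benzyloxazolidin-2-one to give the (3R)-imide F4 and the (3S)-imide F5.
   - The two imides are separated by chromatography or crystallisation, with the assignment secured by X-ray analysis. F4 is then cleaved reductively with LiBH4 (Et2O, MeOH, 0 °C) directly to 11.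

3. Step 13.
   - What may go wrong: solvent may add to the free quinone position, a vinylogous-ester methoxy group may be hydrolysed, or acid-promoted redox chemistry may occur between the liberated phenol and the quinone.
   - Fallback: it sets out from 15 and returns at 21. The MOM group is removed at the alkyne stage (cat. p-TsOH·H2O, MeOH, 40 °C), where no quinone is present, to give the free phenol alkyne F6. Annulation of F6 with 18 under the conditions of step 12 would pass through the phenolic cobaltacycle F7 and deliver 21 directly, so the quinone never meets acid.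

**Further compounds**
F1 | step 12 | 4-{[(3S)-6,8-dimethoxy-7-(methoxymethoxy)chroman-3-yl]ethynyl}-4-hydroxy-2,3-dimethoxycyclobut-2-en-1-one (both carbinol epimers) | COC1=C(OC)C(O)(C#C[C@H]2COc3c(cc(OC)c(OCOC)c3OC)C2)C1=O
F2 | step 6 | racemic 6,8-dimethoxy-7-(methoxymethoxy)chroman-3-carboxylic acid | OC(=O)C1COc2c(cc(OC)c(OCOC)c2OC)C1
F3 | step 6 | racemic mixed anhydride of F2 and pivalic acid | CC(C)(C)C(=O)OC(=O)C1COc2c(cc(OC)c(OCOC)c2OC)C1
F4 | step 6 | (4S)-4-benzyl-3-{[(3R)-6,8-dimethoxy-7-(methoxymethoxy)chroman-3-yl]carbonyl}oxazolidin-2-one | O=C([C@H]1COc2c(cc(OC)c(OCOC)c2OC)C1)N1[C@@H](Cc2ccccc2)COC1=O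
F5 | step 6 | (4S)-4-benzyl-3-{[(3S)-6,8-dimethoxy-7-(methoxymethoxy)chroman-3-yl]carbonyl}oxazolidin-2-one | O=C([C@@H]1COc2c(cc(OC)c(OCOC)c2OC)C1)N1[C@@H](Cc2ccccc2)COC1=O
F6 | step 13 | (3S)-3-ethynyl-6,8-dimethoxychroman-7-ol | C#C[C@H]1COc2c(cc(OC)c(O)c2OC)C1
F7 | step 13 | seven-membered cobaltacycle CoCl(dmgH2)[C(R)=CH–C(O)C(OMe)=C(OMe)C(O)], R = (3R)-7-hydroxy-6,8-dimethoxychroman-3-yl | COC1=C(OC)C(=O)[Co-2]2(Cl)([N+](O)=C(C)C(C)=[N+]2O)C([C@H]3COc4c(cc(OC)c(O)c4OC)C3)=CC1=O
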